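## Retrosynthetic overview

1. The last three ring closures are planned for one flask, starting from the bicyclic keto aldehyde 19. The C2–C3 bond of the carbocycle forms first (acyl-anion addition of an aldehyde to an aryl ketone), then the C3–O–C(=O)–N carbamate, then the N1=C2 imine, so the pyrroline ring of the 3H-indole closes last.
2. Enabling feature: the indolenine C2(=N)–C3(O)(aryl) pair is an acyloin in disguise. C2 sits next to the quaternary CMe2 carbon, so its aldehyde precursor cannot enolize and can only act as acyl-anion donor. The C3 oxygen is 1,3-diaxial to the nitrogen on the aminated carbon of the six-membered carbocycle, so only the correct C3 epimer is trapped as the six-membered carbamate. The ortho nitrogen of the C3 aryl group is placed to close a five-membered ring onto C2.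
3. 19 comes from diene 18 by double ozonolysis; 18 from indolizidine 13 by Suzuki coupling (benzene ring brought in), Wittig methylenation, and nitro reduction/carbamoylation.
4. 13 comes from Pd-catalysed allylation of ring nitronate 11 (amino-bearing quaternary centre); 11 from nitro-Mannich closure of the piperidine; the ring-fusion CH from an organocatalytic Michael addition of 2-methylpropanal to nitroalkene 7; 7 from Boc-D-β-homoproline (pyrrolidine ring and its stereocentre from the chiral pool).
5. Ring order: pyrrolidine (given) → piperidine (step 5) → benzene attached (step 7) → cyclohexanone, then oxazinanone, then 3H-indole pyrroline ring (all in step 11).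

Key step: step 11

Remark on the chemistry: locants C2, C3, C3a and C7a in the text are those of the 3H-indole unit of the target; the carbinol carbon of 5 and 6 is destroyed in the same step and is drawn without configuration; the sense of induction in step 4 is taken to be set by the choice of catalyst enantiomer.

## Route

Step 1
Reactants: 1 (2R)-2-[1-(tert-butoxycarbonyl)pyrrolidin-2-yl]acetic acid (Boc-D-β-homoproline)
Product: 2 tert-butyl (2R)-2-(2-hydroxyethyl)pyrrolidine-1-carboxylate
Conditions: BH3·SMe2, THF, 0→23 °C; MeOH quench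
Reagents that add atoms: none
Why: Borane reduces the carboxylic acid chemoselectively in the presence of the carbamate (borane reduction of acids) and the stereocentre is not touched.

Step 2
Reactants: 2 tert-butyl (2R)-2-(2-hydroxyethyl)pyrrolidine-1-carboxylate
Product: 3 tert-butyl (2R)-2-(2-oxoethyl)pyrrolidine-1-carboxylate
Conditions: Dess–Martin periodinane, CH2Cl2, 23 °C
Reagents that add atoms: none
Why: Dess–Martin oxidation stops at the aldehyde under near-neutral conditions that leave the Boc group and the centre β to the new carbonyl alone.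

Step 3
Reactants: 3 tert-butyl (2R)-2-(2-oxoethyl)pyrrolidine-1-carboxylate; 4 nitromethane
Product: 7 tert-butyl (2R)-2-[(2E)-3-nitroprop-2-en-1-yl]pyrrolidine-1-carboxylate, via nitro alcohol 5 (not isolated), via mesylate 6 (not isolated)
Conditions: MeNO2 (10 equiv), tetramethylguanidine (10 mol %), THF, 0 °C; then MsCl, iPr2NEt, CH2Cl2, −40→0 °C
Reagents that add atoms: none
Why: A Henry addition followed by E1cB loss of the mesylate should give the thermodynamically preferred (E)-nitroalkene, and the low temperature and hindered base are chosen to limit migration of the double bond out of conjugation.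

Step 4
Reactants: 7 tert-butyl (2R)-2-[(2E)-3-nitroprop-2-en-1-yl]pyrrolidine-1-carboxylate; 8 2-methylpropanal
Product: 9 tert-butyl (2R)-2-[(2R)-3,3-dimethyl-2-(nitromethyl)-4-oxobutyl]pyrrolidine-1-carboxylate
Conditions: 8 (3 equiv), primary amine–thiourea catalyst derived from trans-cyclohexane-1,2-diamine (20 mol %, the enantiomer that delivers the (R) centre), H2O (5 equiv), CH2Cl2, 23 °C
Reagents that add atoms: none
Why: This is an enamine-mediated Michael addition of an α,α-disubstituted aldehyde to a nitroalkene held by the thiourea, in which the catalyst (reagent control) sets the future ring-fusion centre as (R) while the same bond creates the gem-dimethyl quaternary carbon.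

Step 5
Reactants: 9 tert-butyl (2R)-2-[(2R)-3,3-dimethyl-2-(nitromethyl)-4-oxobutyl]pyrrolidine-1-carboxylate
Product: 11 2-methyl-2-[(6R,7R,8aR)-6-nitrooctahydroindolizin-7-yl]propanal, via pyrrolidinium trifluoroacetate 10 (not isolated)
Conditions: TFA, CH2Cl2, 0→23 °C; evaporate; then 37% aq. CH2O (1.1 equiv), Et3N, EtOH, 23→40 °C
Reagents that add atoms: formaldehyde, C=O
Why: After Boc cleavage the formaldehyde iminium of the pyrrolidine should be attacked by the nitronate in an intramolecular nitro-Mannich (aza-Henry) reaction (6-endo-trig) that closes the piperidine ring, the two existing centres placing both ring substituents equatorial, while the nitro-bearing carbon stays epimerizable (equatorial nitro expected) and is planarized again in step 6, and the hindered non-enolizable aldehyde can engage the amine only reversibly.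

Step 6
Reactants: 11 2-methyl-2-[(6R,7R,8aR)-6-nitrooctahydroindolizin-7-yl]propanal; 12 2,3-dibromoprop-1-ene
Product: 13 2-[(6S,7R,8aR)-6-(2-bromoprop-2-en-1-yl)-6-nitrooctahydroindolizin-7-yl]-2-methylpropanal
Conditions: Pd2(dba)3 (2.5 mol %), PPh3 (12 mol %), Cs2CO3, THF, 0→23 °C
Reagents that add atoms: none
Why: In this Tsuji–Trost C-allylation zerovalent palladium inserts into the allylic and not the vinylic C–Br bond, and the symmetrical 2-bromo-π-allyl complex of divalent palladium should attack the planar ring nitronate anti to the bulky neighbouring quaternary substituent, so that the new chain enters trans to it (equatorial) and the nitro group ends axial, which sets the amino-bearing quaternary centre as (6S).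

Step 7
Reactants: 13 2-[(6S,7R,8aR)-6-(2-bromoprop-2-en-1-yl)-6-nitrooctahydroindolizin-7-yl]-2-methylpropanal; 14 tert-butyl N-[2-(4,4,5,5-tetramethyl-1,3,2-dioxaborolan-2-yl)phenyl]carbamate
Product: 15 tert-butyl N-[2-(3-{(6S,7R,8aR)-7-(2-methyl-1-oxopropan-2-yl)-6-nitrooctahydroindolizin-6-yl}prop-1-en-2-yl)phenyl]carbamate
Conditions: PdCl2(dppf) (5 mol %), K3PO4, 1,4-dioxane/H2O, 60 °C
Reagents that add atoms: none
Why: A Suzuki–Miyaura coupling of the 2-bromoalkene with the ortho-(Boc-amino)aryl pinacol boronate brings in the benzene ring, and the tertiary nitro group and the non-enolizable aldehyde should tolerate the mild aqueous base with no stereocentre involved.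

Step 8
Reactants: 15 tert-butyl N-[2-(3-{(6S,7R,8aR)-7-(2-methyl-1-oxopropan-2-yl)-6-nitrooctahydroindolizin-6-yl}prop-1-en-2-yl)phenyl]carbamate
Product: 16 tert-butyl N-[2-(3-{(6S,7R,8aR)-7-(2-methylbut-3-en-2-yl)-6-nitrooctahydroindolizin-6-yl}prop-1-en-2-yl)phenyl]carbamate
Conditions: Ph3PCH3Br (3.0 equiv), KHMDS (2.9 equiv), THF, 0→23 °C
Reagents that add atoms: methylenetriphenylphosphorane, C=P(c1ccccc1)(c1ccccc1)c1ccccc1
Why: Wittig methylenation stores the aldehyde as a vinyl group that ozonolysis returns in step 10, so that the primary amine freed in step 9 cannot condense onto it to a five-membered cyclic imine, and the excess ylide allows for the acidic anilide N–H.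

Step 9
Reactants: 16 tert-butyl N-[2-(3-{(6S,7R,8aR)-7-(2-methylbut-3-en-2-yl)-6-nitrooctahydroindolizin-6-yl}prop-1-en-2-yl)phenyl]carbamate
Product: 18 phenyl N-[(6S,7R,8aR)-6-(2-{2-[(tert-butoxycarbonyl)amino]phenyl}prop-2-en-1-yl)-7-(2-methylbut-3-en-2-yl)octahydroindolizin-6-yl]carbamate, via amine 17 (not isolated)
Conditions: Zn dust, AcOH/THF, 23→50 °C; filter; then PhOCOCl (1.05 equiv), pyridine, CH2Cl2, −20→0 °C
Reagents that add atoms: phenyl chloroformate, O=C(Cl)Oc1ccccc1
Why: Zinc/acetic acid reduction of the tertiary nitro group should leave the alkenes and the Boc group intact and breaks no bond at the stereocentre, and the only nucleophilic primary amine is then acylated to the phenyl carbamate, an activated carbamoyl donor for step 11.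

Step 10
Reactants: 18 phenyl N-[(6S,7R,8aR)-6-(2-{2-[(tert-butoxycarbonyl)amino]phenyl}prop-2-en-1-yl)-7-(2-methylbut-3-en-2-yl)octahydroindolizin-6-yl]carbamate
Product: 19 phenyl N-[(6S,7R,8aR)-6-(2-{2-[(tert-butoxycarbonyl)amino]phenyl}-2-oxoethyl)-7-(2-methyl-1-oxopropan-2-yl)octahydroindolizin-6-yl]carbamate
Conditions: TsOH·H2O (1.1 equiv), O3, CH2Cl2/MeOH, −78 °C; then Me2S, −78→23 °C; aq. NaHCO3
Reagents that add atoms: ozone, [O-][O+]=O
Why: Ozonolysis with reductive work-up should cleave both terminal alkenes at once to the aryl ketone and the neopentyl aldehyde, while protonation shields the tertiary amine from oxidation.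

Step 11
Reactants: 19 phenyl N-[(6S,7R,8aR)-6-(2-{2-[(tert-butoxycarbonyl)amino]phenyl}-2-oxoethyl)-7-(2-methyl-1-oxopropan-2-yl)octahydroindolizin-6-yl]carbamate
Product: 23 penicimutamide C, via hydroxy ketone 20 (not isolated), via bridged carbamate 21 (not isolated), via aminophenyl ketone 22 (not isolated)
Conditions: 2-(pentafluorophenyl)-6,7-dihydro-5H-pyrrolo[2,1-c][1,2,4]triazol-2-ium tetrafluoroborate (20 mol %), DBU (1.5 equiv), THF, 23→45 °C; then TFA, CH2Cl2, 23 °C; aq. NaHCO3
Reagents that add atoms: none
Why: Proposed new method: the carbene from the triazolium salt adds to the only aldehyde, which is neopentyl and non-enolizable so that aldol paths are shut, and the resulting hydroxy-enamine (acyl-anion equivalent) attacks the aryl ketone (6-exo-trig) to close the cyclohexanone ring as the tertiary alkoxide of 20; the closest known reaction is the intramolecular crossed aldehyde–ketone benzoin cyclization, and what is new is the α-quaternary aldehyde donor and the capture of the alkoxide in the same flask. The new stereocentre C3 is set in this C–C bond formation by a chair transition state with the aryl group equatorial and the oxygen axial, because the axial site is flanked by the axial carbamate nitrogen on the aminated ring carbon and by an axial methyl of the CMe2 group, and since the benzoin step is reversible a wrong epimer can return to 19. Only the epimer whose C3 oxygen is 1,3-diaxial to the N–H carbamate can displace phenoxide (6-exo-trig transcarbamoylation) to give the bridged oxazinanone 21, which makes the sequence irreversible and stereoconvergent. TFA then removes the Boc group and the freed aniline nitrogen of 22 adds to the C2 ketone (5-exo-trig) and loses water, closing the 3H-indole ring as the last ring. By then C3 is a bridgehead next to a carbonyl, so acid cannot ionize the benzylic C–O bond. The selectivity needed is chemoselectivity, and the substrate secures it with one aldehyde (donor), one ketone (acceptor), one activated carbamate, and a C2 ketone that has no enolizable neighbour once C3 is quaternary.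

## Compound list

1 | (2R)-2-[1-(tert-butoxycarbonyl)pyrrolidin-2-yl]acetic acid (Boc-D-β-homoproline) | CC(C)(C)OC(=O)N1CCC[C@@H]1CC(=O)O | starting material
2 | tert-butyl (2R)-2-(2-hydroxyethyl)pyrrolidine-1-carboxylate | CC(C)(C)OC(=O)N1CCC[C@@H]1CCO | intermediate
3 | tert-butyl (2R)-2-(2-oxoethyl)pyrrolidine-1-carboxylate | CC(C)(C)OC(=O)N1CCC[C@@H]1CC=O | intermediate
4 | nitromethane | C[N+](=O)[O-] | starting material
5 | tert-butyl (2R)-2-(2-hydroxy-3-nitropropyl)pyrrolidine-1-carboxylate (both carbinol epimers) | CC(C)(C)OC(=O)N1CCC[C@@H]1CC(O)C[N+](=O)[O-] | intermediate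
6 | tert-butyl (2R)-2-[2-(methanesulfonyloxy)-3-nitropropyl]pyrrolidine-1-carboxylate (both epimers) | CC(C)(C)OC(=O)N1CCC[C@@H]1CC(OS(C)(=O)=O)C[N+](=O)[O-] | intermediate
7 | tert-butyl (2R)-2-[(2E)-3-nitroprop-2-en-1-yl]pyrrolidine-1-carboxylate | CC(C)(C)OC(=O)N1CCC[C@@H]1C/C=C/[N+](=O)[O-] | intermediate
8 | 2-methylpropanal | CC(C)C=O | starting material
9 | tert-butyl (2R)-2-[(2R)-3,3-dimethyl-2-(nitromethyl)-4-oxobutyl]pyrrolidine-1-carboxylate | CC(C)(C)OC(=O)N1CCC[C@@H]1C[C@H](C(C)(C)C=O)C[N+](=O)[O-] | intermediate
10 | (2R)-2-[(2R)-3,3-dimethyl-2-(nitromethyl)-4-oxobutyl]pyrrolidin-1-ium trifluoroacetate | [O-]C(=O)C(F)(F)F.[NH2+]1CCC[C@@H]1C[C@H](C(C)(C)C=O)C[N+](=O)[O-] | intermediate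
11 | 2-methyl-2-[(6R,7R,8aR)-6-nitrooctahydroindolizin-7-yl]propanal (equatorial nitro epimer drawn; the nitro carbon is epimerizable) | [O-][N+](=O)[C@H]1CN2CCC[C@@H]2C[C@@H]1C(C)(C)C=O | intermediate
12 | 2,3-dibromoprop-1-ene | C=C(Br)CBr | starting material
13 | 2-[(6S,7R,8aR)-6-(2-bromoprop-2-en-1-yl)-6-nitrooctahydroindolizin-7-yl]-2-methylpropanal | C=C(Br)C[C@]1(CN2CCC[C@@H]2C[C@@H]1C(C)(C)C=O)[N+](=O)[O-] | intermediate
14 | tert-butyl N-[2-(4,4,5,5-tetramethyl-1,3,2-dioxaborolan-2-yl)phenyl]carbamate | CC(C)(C)OC(=O)Nc1ccccc1B1OC(C)(C)C(C)(C)O1 | starting material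
15 | tert-butyl N-[2-(3-{(6S,7R,8aR)-7-(2-methyl-1-oxopropan-2-yl)-6-nitrooctahydroindolizin-6-yl}prop-1-en-2-yl)phenyl]carbamate | C=C(c1ccccc1NC(=O)OC(C)(C)C)C[C@]2(CN3CCC[C@@H]3C[C@@H]2C(C)(C)C=O)[N+](=O)[O-] | intermediate
16 | tert-butyl N-[2-(3-{(6S,7R,8aR)-7-(2-methylbut-3-en-2-yl)-6-nitrooctahydroindolizin-6-yl}prop-1-en-2-yl)phenyl]carbamate | C=C(c1ccccc1NC(=O)OC(C)(C)C)C[C@]2(CN3CCC[C@@H]3C[C@@H]2C(C)(C)C=C)[N+](=O)[O-] | intermediate
17 | tert-butyl N-[2-(3-{(6S,7R,8aR)-6-amino-7-(2-methylbut-3-en-2-yl)octahydroindolizin-6-yl}prop-1-en-2-yl)phenyl]carbamate | C=C(c1ccccc1NC(=O)OC(C)(C)C)C[C@]2(CN3CCC[C@@H]3C[C@@H]2C(C)(C)C=C)N | intermediate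
18 | phenyl N-[(6S,7R,8aR)-6-(2-{2-[(tert-butoxycarbonyl)amino]phenyl}prop-2-en-1-yl)-7-(2-methylbut-3-en-2-yl)octahydroindolizin-6-yl]carbamate | C=C(c1ccccc1NC(=O)OC(C)(C)C)C[C@]2(CN3CCC[C@@H]3C[C@@H]2C(C)(C)C=C)NC(=O)Oc4ccccc4 | intermediate
19 | phenyl N-[(6S,7R,8aR)-6-(2-{2-[(tert-butoxycarbonyl)amino]phenyl}-2-oxoethyl)-7-(2-methyl-1-oxopropan-2-yl)octahydroindolizin-6-yl]carbamate (open form drawn; may rest as the cyclic N-carbamoyl hemiaminal, which reopens under base) | O=C(c1ccccc1NC(=O)OC(C)(C)C)C[C@]2(CN3CCC[C@@H]3C[C@@H]2C(C)(C)C=O)NC(=O)Oc4ccccc4 | intermediate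
20 | tricyclic α-hydroxy ketone: cyclohexanone formed by joining the aldehyde carbon of 19 to its ketone carbon; tertiary (S) carbinol carbon bearing the 2-(Boc-amino)phenyl group with OH syn to the phenyl carbamate nitrogen | CC1(C)C(=O)[C@@](O)(c3ccccc3NC(=O)OC(C)(C)C)C[C@]2(CN4CCC[C@@H]4C[C@H]12)NC(=O)Oc5ccccc5 | intermediate
21 | bridged carbamate ketone: as 20 with the tertiary oxygen acylated by the carbamate carbonyl (phenol lost), a six-membered cyclic carbamate spanning the two 1,3-related ring carbons; aniline still Boc-protected | CC1(C)C(=O)[C@@]2(c3ccccc3NC(=O)OC(C)(C)C)C[C@]4(CN5CCC[C@@H]5C[C@H]14)NC(=O)O2 | intermediate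
22 | 2-aminophenyl ketone: 21 without the Boc group | CC1(C)C(=O)[C@@]2(c3ccccc3N)C[C@]4(CN5CCC[C@@H]5C[C@H]14)NC(=O)O2 | intermediate
23 | penicimutamide C | CC1(C)C2=Nc3ccccc3[C@@]23C[C@]2(CN4CCC[C@@H]4C[C@H]12)NC(=O)O3 | target

## Step count and risks

Total step count: 11. Longest linear sequence: 11 steps (1 → 23); compounds 4, 8, 12 and 14 are purchased.

Steps most likely to fail:

Step 11 (proposed new method). What may go wrong is slow formation of the acyl-anion equivalent from the α-quaternary aldehyde, with base-induced β-elimination of the carbamate from the aryl ketone or an α-ketol shift of the tertiary alkoxide overtaking ring closure. The fallback closes the same C–C bond reductively. It sets out from 19: SmI2 in THF/t-BuOH at −78 °C should effect a ketyl–aldehyde pinacol cyclization to the cis-diol F1. DBU in THF should then let the tertiary alkoxide displace phenoxide to give the bridged carbamate alcohol F2. Dess–Martin oxidation of the remaining hindered secondary alcohol comes back to the route at 21, from which TFA closes the 3H-indole ring as in step 11.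

Step 6. What may go wrong is steric retardation of C-allylation at the ring nitronate, which lies next to a carbon carrying a quaternary substituent, so that O-allylation or recovery of 11 takes over. The fallback reverses the order of the two C–C bond formations at the nitro carbon. It sets out from 9: the same palladium-catalysed allylation with 12 on the unhindered primary nitronate should give the acyclic bromoallyl nitro aldehyde F3 (epimers at the nitro carbon). TFA should give its pyrrolidinium salt F4, and formaldehyde/Et3N then closes the piperidine by an intramolecular nitro-Mannich reaction that forms the quaternary centre and comes back to the route at 13. That closure is reversible, so the epimer with axial nitro and equatorial bromoallyl chain can accumulate.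

Step 4. What may go wrong is isomerization of the nitroalkene out of conjugation under the amine catalyst and low reactivity of the aliphatic acceptor, which would erode facial selectivity. The fallback replaces the catalytic enamine addition by a stoichiometric ester-enolate addition. It sets out from 7: the lithium enolate of methyl 2-methylpropanoate (LDA, THF, −78 °C) should add to give the nitro ester F5, formed as a mixture at the new centre from which the (R) epimer is separated. DIBAL-H at −78 °C then reduces the ester to the aldehyde and comes back to the route at 9.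

## Further compounds

F1 | step 11 | cis-diol from pinacol cyclization of 19 (secondary OH at the former aldehyde carbon, tertiary benzylic OH at the former ketone carbon, phenyl carbamate intact) | CC1(C)[C@H](O)[C@@](O)(c3ccccc3NC(=O)OC(C)(C)C)C[C@]2(CN4CCC[C@@H]4C[C@H]12)NC(=O)Oc5ccccc5
F2 | step 11 | bridged carbamate alcohol (oxazinanone closed, secondary OH next to the CMe2 carbon still present) | CC1(C)[C@H](O)[C@@]2(c3ccccc3NC(=O)OC(C)(C)C)C[C@]4(CN5CCC[C@@H]5C[C@H]14)NC(=O)O2
F3 | step 6 | tert-butyl (2R)-2-[(2R)-2-(3-bromo-1-nitrobut-3-en-1-yl)-3,3-dimethyl-4-oxobutyl]pyrrolidine-1-carboxylate (epimers at the nitro carbon) | CC(C)(C)OC(=O)N1CCC[C@@H]1C[C@H](C(C)(C)C=O)C(CC(Br)=C)[N+](=O)[O-]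
F4 | step 6 | (2R)-2-[(2R)-2-(3-bromo-1-nitrobut-3-en-1-yl)-3,3-dimethyl-4-oxobutyl]pyrrolidin-1-ium trifluoroacetate | [O-]C(=O)C(F)(F)F.[NH2+]1CCC[C@@H]1C[C@H](C(C)(C)C=O)C(CC(Br)=C)[N+](=O)[O-]
F5 | step 4 | methyl (3R)-4-[(2R)-1-(tert-butoxycarbonyl)pyrrolidin-2-yl]-2,2-dimethyl-3-(nitromethyl)butanoate | CC(C)(C)OC(=O)N1CCC[C@@H]1C[C@H](C(C)(C)C(=O)OC)C[N+](=O)[O-]
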